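In the first minutes of a run the enzyme Z and the pairing of X into X2 draw on the same substrate, and two chemists at the board dispute whether that matters.

all flasks: Z 1.9 µM
- gamma: X 19 mM (fed, over 4.80 h); time 6.0 h; all but X at the start; X goes in evenly over 4.80 h, the run ends at 6.0 h
- epsilon: X 19 mM; time 6.0 h; everything together in a closed stirred flask, run for 6.0 h
- eta: X 19 mM; a single well-mixed tank run continuously and read at steady state, 6.0 h in it on average

    X + Z → D + Z, rate k1*[X]*[Z]/(1 + ([X]/Km1) + ([D]/Kp1)) (Km1 = 1.8 mM, Kp1 = 9.7 mM, k1 = 40000 L mol⁻¹ min⁻¹)
    X + D → X.D (k2 = 0.10 L mol⁻¹ min⁻¹)
    2 X → X2 (k3 = 0.19 L mol⁻¹ min⁻¹)

- percent here means X units held: one X.D or X2 counts as two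
- for a step with 2 of a species take k times the square, and two of it per event
- the stated concentrations are those of everything mixed, before any reaction; amounts are the same in each set-up
- the feed brings no volume worth counting
- run time (gamma): 6.0 h

1. the set-up with the highest amount of D at the outlet or at the end, in percent of the X put in ("none" if the first two lie within 2 percentage points) (gamma / epsilon / eta / none)
2. amount of D at the outlet or at the end, in percent of the X put in, gamma
3. amount of D at the outlet or at the end, in percent of the X put in, epsilon
4. amount of D at the outlet or at the end, in percent of the X put in, eta

The first chemist takes the ceiling view. X stands at 19 mM against a Km1 of 1.8 mM, so she puts Z at its top rate, k1 times Z times Km1, which is 0.137 mM min⁻¹. At that rate the charge needs 2.31 h, which is shorter than the run. In her view the closed flask epsilon finishes in time and dosing gains nothing.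

The second chemist, and I with him, divides the two rates instead. X lost to pairing per X passed through Z is the loss ratio, a selectivity factor: X over the pairing scale, times the brake. The pairing scale is k1 times Z over twice k3, here 200 mM. The brake is the denominator of the enzyme's rate law.

In powers of ten, the scale is ten times the charge, but at the start of epsilon the brake is 11.6, also about ten times. The two cancel, and the ratio is 1.10. In the fed flask gamma, X need stand where Z takes up the feed, 1.68 mM before D gathers. There the ratio is 0.0162, lower by 1.83 powers of ten. My reckoning gives ratios, not yields: it ranks gamma above epsilon and goes no further.

The forecast sides with him and names gamma: gamma 87 % (84 % to 90 %), epsilon 70.5 % (67 % to 74 %), eta 75.5 % (72 % to 79 %). Its ground is that adding everything at once “lets the second-order dimerisation take much of the X early”.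

The simulation puts gamma ahead with 87.5 %, then the tank eta with 75.4 % and epsilon with 69.5 %, each inside the forecast's range.

Slow dosing is worth 18 percentage points to gamma, whose answer without it is 69.5 %. At gamma's reading of 2.94 mM for peak X, with D taken at its final amount, two moments set side by side, the loss ratio is 0.0639. In the tank eta, with 2.02 mM of X and D as at the outlet, it is 0.0364. Her side lies toward smaller charges: at 16.2 mM of X, where the starting ratio is 0.810, epsilon's answer has moved by 5 points.

The numbers are assumed; the result is computed.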